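## The problem

Target 19 is a 1-aryl-1,2-dihydronaphthalene lignan. In the numbering used throughout, ring B holds C1 (CH bearing the pendant aryl group), C2 (CH bearing C9H2OH), C3 (bearing the formyl carbon C10) and C4 (=CH); the fusion carbons are C4a and C8a (C8a on C1); ring A carries H at C5, OMe at C6, OH at C7 and OMe at C8. Ring B must be closed onto a ring A that is substituted everywhere but C5, with C1 on the carbon next to a methoxy group (C8a) and C4 on the carbon para to the C7 hydroxyl (C4a). A plain ortho Friedel–Crafts closure from an aryl group already on C1 would give the isomeric 5,6,7-oxygenation pattern. The two adjacent stereocentres, C1 (S) and C2 (R), are trans on ring B. C1 is doubly benzylic and para-hydroxybenzylic, so it ionises and epimerises under acid, whereas C2 is an ordinary tertiary carbon; C2 can therefore be set first with absolute control and left to dictate C1, not the reverse. The free 2,6-dimethoxyphenols oxidise easily to quinone methides, the enal invites conjugate addition, and the dihydronaphthalene can aromatise or shift its double bond under base, so C10 and the free hydroxyls should appear late and under mild conditions. The enabling feature is that ring A and the pendant aryl group are the same 4-hydroxy-3,5-dimethoxyphenyl unit. Moving C1 from C8a back to C4a turns the skeleton into the bis(aryl)methyl alkyne 15, in which C1 is not stereogenic and C4a is the nucleophilic para carbon of a phenol.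

## Retrosynthesis

**Endgame, 19 back to 17.** The O–Si bond at C9 is cut (19 from the TIPS ether 18), then C3–C10 (18 from the alkenyl iodide 17 and a one-carbon formyl source). Cutting C3–C10 is dictated by the key step, where C3 is an alkyne carbon, and it means the enal exists for one step only. The reverse order would expose the C9 hydroxyl to the acyl–palladium intermediate and invite butenolide formation. 17 lacks one carbon of the target; the forward steps must formylate an alkenyl iodide beside two hindered phenols and then remove one silyl group without base.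

**Key disconnection, 17 back to 15.** The bonds C1–C8a and C4–C4a are cut. In the forward sense C4–C4a forms first by ipso attack of a phenol on the activated alkyne (spirodienone 16), then C1 moves from C4a to C8a. Cutting C1–C8a alone is the classical cationic closure, but it needs ring A already on C4, a defined alkene geometry and two different aryl fragments. Cutting C4–C4a alone, by ortho attack of a C1-bound aryl group, gives the wrong ring A pattern. The double cut removes ring B and the C1 stereocentre together: 15 is acyclic, has one stereocentre and two identical aryl groups. The forward reaction must choose ipso over ortho attack, migrate C1 rather than C4, and leave the spectator aryl group trans to the C2 substituent; iodine ends up on C3, where C10 is needed.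

**Alkyne, 15 back to 13.** The triple bond is traced to aldehyde 13 by removing C4 (one-carbon homologation), and the two phenolic O–Si bonds are cut in the same operation (via 14). Displacement at C2 by an acetylide would need clean inversion at a hindered centre; the homologation does not touch C2. 13 has the same skeleton less one carbon. The forward reaction must neither epimerise the α-stereocentre nor eliminate the β-silyloxy group.

**Stereocentre C2, 13 back to 8.** Functional-group changes lead from 13 through acetal 12 and alcohol 11 to imide 10. The C2–C3 bond is then cut to the enolate 9 of imide 8 and a formyl cation equivalent. Of the three bonds at C2 that an auxiliary could control, this one is preferred. Cutting C1–C2 would mean alkylating a β-oxygenated enolate with a benzhydryl cation, and cutting C2–C9 gives an aldol-type imide. The chosen cut delivers C3 and C9 already differentiated, as acetal and acyl carbon. 8 has no stereocentre outside the auxiliary. The forward alkylation must take place on a hindered β,β-diaryl enolate with high facial selectivity.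

**Achiral backbone, 8 back to 1 and 2.** The N–acyl bond of 8 is cut to acid 5 (activated as 7) and oxazolidinone 6; the phenolic O–Si bonds of 5 lead to 3 (forward via silyl ester 4); one C1–aryl bond of 3 is cut to sinapic acid 1 and 2,6-dimethoxyphenol 2. Because the aryl groups are identical, either C1–aryl bond gives the same two commercial phenols in one step, whereas a conjugate addition of an aryl metal would need protecting-group steps first. The forward hydroarylation must go through the position para to the hydroxyl of 2.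

## Roads not taken

**Alternative 1:** The cut removes C8a–C1 and C1–C2, so C1 enters as a one-carbon unit. Ring A would come as the ortho-bromo arylidene succinate A1, which already carries C4, C3, C2 and both ester carbons, and C1 with its aryl group as the tosylhydrazone A2. With Pd2(dba)3, a chiral phosphine and LiOtBu, oxidative addition of A1, carbene formation from A2, migratory insertion (C8a–C1) and attack of the C2 ester enolate on the η3-benzylpalladium (C1–C2) would close ring B to the trans diester A3.
- Merits: it is convergent, the chirality comes from a catalyst, the bromine fixes where C1 joins ring A so no migration selectivity is at stake, and C10 is present as the C3 ester.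
- Weak points: the bromide of A1 is flanked by a methoxy group and the alkenyl chain, so oxidative addition will be slow. The enolate is an extended dienolate that can move the double bond or react at C4. One ligand would have to control C1 and C2 together. After the annulation the C2 ester must become CH2OH and the conjugated C3 ester CHO without epimerising C2, and two benzyl ethers must be removed beside a styrene and an enal, where hydrogenolysis is excluded.
- Comparison: this road is better in catalytic asymmetric induction and convergence. The chosen plan sets against it a C2 centre fixed by auxiliary chemistry, no ester differentiation, protecting groups that fall to fluoride or carbonate, and a two-step endgame.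

**Alternative 2:** The cut through C4a–C8a and C7–C8 removes ring A altogether. The precursor is the furan-tethered ynal A4, a 4-methoxyfuran joined through C4=C3(CO2Me)–C2–C1 to an alkynal. On heating, the furan would add across the ynal, the oxanorbornadiene would open and tautomerise to the C7 phenol, and rings A and B would both be formed in A5.
- Merits: the ring A pattern is built unambiguously, the step needs no reagent, and intramolecular furan Diels–Alder aromatisation is a known reaction class; in that respect it stands on firmer ground than the chosen key step.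
- Weak points: A4 needs a long linear synthesis with both C1 and C2 set beforehand, C1 being propargylic, benzylic and easily epimerised. The 3-alkoxyfuran and the ynal are fragile. The product A5 carries CHO at C8 where OMe is needed, so a Dakin oxidation and an O-methylation that spares the C7 hydroxyl must follow, together with ester-to-aldehyde adjustment and debenzylation.
- Comparison: the chosen plan accepts a less precedented key step in exchange for a much shorter route from two symmetrical, commercial phenols and no oxygenation changes after ring closure.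

**Alternative 3:** C4 is removed as a one-carbon unit. The indanone A6 (from a Nazarov cyclisation of an aryl vinyl ketone) would react with trimethylsilyldiazomethane under BF3·OEt2 or Sc(OTf)3; ring A carbon C4a migrates, C4–C4a and C3–C4 form, and the trans 3-tetralone A7 results after protodesilylation.
- Merits: each bond-forming event belongs to a known reaction type, the trans relationship is thermodynamically secured next to the ketone, and the C3 carbonyl is a defined handle.
- Weak points: the Nazarov step gives no absolute stereocontrol on such a substrate. The ketone of A6 is conjugated to the electron-rich ring and poorly electrophilic, while the product ketone is more reactive and can be homologated again. Aryl versus alkyl migration is not assured. A7 enolises toward C2 and still needs enol triflate formation, formylation and debenzylation beside the alkene.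
- Comparison: the precedent for each step is better here. The chosen plan offers absolute control from a single auxiliary step and a ring-closing step that leaves C3 as an iodide, one carbonylation away from the enal.

Key step: step 9

## Route

Remark on the chemistry: the target is taken as the (1S,2R) isomer encoded in its SMILES, with the C1 aryl group and the C2 hydroxymethyl group trans; ring B compounds are named with the lignan numbering defined above. Abbreviations: TBS = tert-butyldimethylsilyl, TIPS = triisopropylsilyl.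

Step 1
Reactants: 1 sinapic acid; 2 2,6-dimethoxyphenol
Product: 3 3,3-bis(4-hydroxy-3,5-dimethoxyphenyl)propanoic acid
Conditions: 2 (3 equiv), CF3CO2H/CH2Cl2, rt to 40 °C
Reagents that add atoms: none
Why: Brønsted-acid hydroarylation of a cinnamic acid (Friedel–Crafts conjugate alkylation): protonation of 1 gives a para-hydroxybenzylic cation that 2 captures at the carbon para to its hydroxyl, the favoured and least hindered site of a 2,6-dialkoxyphenol; both ortho positions of 2 are blocked, so no dihydrocoumarin can form, and the identical aryl groups mean no stereocentre arises.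

Step 2
Reactants: 3 3,3-bis(4-hydroxy-3,5-dimethoxyphenyl)propanoic acid
Product: 5 3,3-bis[4-(TBS-oxy)-3,5-dimethoxyphenyl]propanoic acid, via silyl ester 4 (not isolated)
Conditions: TBSCl, imidazole, DMF, rt; then AcOH/THF/H2O, rt
Reagents that add atoms: tert-butyldimethylsilyl chloride, CC(C)(C)[Si](C)(C)Cl
Why: Silylation of the two hindered phenols with TBSCl/imidazole; the silyl ester formed alongside is far more labile than an aryl silyl ether and is hydrolysed selectively by aqueous acetic acid.

Step 3
Reactants: 5 3,3-bis[4-(TBS-oxy)-3,5-dimethoxyphenyl]propanoic acid; 6 (S)-4-benzyl-2-oxazolidinone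
Product: 8 (4S)-4-benzyl-3-{3,3-bis[4-(TBS-oxy)-3,5-dimethoxyphenyl]propanoyl}oxazolidin-2-one, via mixed pivalic anhydride 7 (not isolated)
Conditions: t-BuCOCl, Et3N, THF, −20 °C; then 6, LiCl, rt
Reagents that add atoms: none
Why: N-Acylation of the oxazolidinone through the mixed pivalic anhydride under LiCl/Et3N activation; the tert-butyl group directs attack to the desired acyl carbon and no stereocentre is formed.

Step 4
Reactants: 8 (4S)-4-benzyl-3-{3,3-bis[4-(TBS-oxy)-3,5-dimethoxyphenyl]propanoyl}oxazolidin-2-one
Product: 10 (4S)-4-benzyl-3-{(2R)-3,3-bis[4-(TBS-oxy)-3,5-dimethoxyphenyl]-2-(dimethoxymethyl)propanoyl}oxazolidin-2-one, via chlorotitanium enolate 9 (not isolated)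
Conditions: TiCl4, i-Pr2NEt, CH2Cl2, 0 °C; then HC(OMe)3, 0 °C
Reagents that add atoms: trimethyl orthoformate, COC(OC)OC
Why: Evans-type asymmetric alkylation of a chelated chlorotitanium (Z)-enolate, formed by soft enolisation, with the dimethoxycarbenium ion from the orthoformate; the benzyl group of the auxiliary shields one face, the electrophile enters anti to it, and C2 is set as (R) in 10, the arrangement that becomes (R) at C2 of 15 and of 19.

Step 5
Reactants: 10 (4S)-4-benzyl-3-{(2R)-3,3-bis[4-(TBS-oxy)-3,5-dimethoxyphenyl]-2-(dimethoxymethyl)propanoyl}oxazolidin-2-one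
Product: 11 (2S)-3,3-bis[4-(TBS-oxy)-3,5-dimethoxyphenyl]-2-(dimethoxymethyl)propan-1-ol
Conditions: LiBH4, MeOH (1 equiv), THF, 0 °C to rt
Reagents that add atoms: none
Why: Reductive cleavage of the N-acyl oxazolidinone with LiBH4 gives the primary alcohol and releases the auxiliary for recovery; the acetal and silyl ethers are inert, and C2 is no longer α to a carbonyl group.

Step 6
Reactants: 11 (2S)-3,3-bis[4-(TBS-oxy)-3,5-dimethoxyphenyl]-2-(dimethoxymethyl)propan-1-ol
Product: 12 (2S)-3,3-bis[4-(TBS-oxy)-3,5-dimethoxyphenyl]-2-(dimethoxymethyl)propyl TIPS ether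
Conditions: TIPSCl, imidazole, DMAP (cat.), DMF, rt to 40 °C
Reagents that add atoms: triisopropylsilyl chloride, CC(C)[Si](Cl)(C(C)C)C(C)C
Why: Imidazole-promoted silylation of a primary alcohol; the chloride is preferred to the silyl triflate because silyl triflates with pyridine bases are known to cleave dimethyl acetals.

Step 7
Reactants: 12 (2S)-3,3-bis[4-(TBS-oxy)-3,5-dimethoxyphenyl]-2-(dimethoxymethyl)propyl TIPS ether
Product: 13 (2S)-3,3-bis[4-(TBS-oxy)-3,5-dimethoxyphenyl]-2-[(TIPS-oxy)methyl]propanal
Conditions: Amberlyst-15, acetone/H2O, rt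
Reagents that add atoms: water, O
Why: Acid-catalysed acetal hydrolysis on a sulfonic acid resin; a primary TIPS ether and aryl TBS ethers withstand these conditions, and the α-branched aldehyde is taken on crude so that enolisation at C2 has little time to occur.

Step 8
Reactants: 13 (2S)-3,3-bis[4-(TBS-oxy)-3,5-dimethoxyphenyl]-2-[(TIPS-oxy)methyl]propanal
Product: 15 4,4'-{(2R)-2-[(TIPS-oxy)methyl]but-3-yne-1,1-diyl}bis(2,6-dimethoxyphenol), via bis-silyl alkyne 14 (not isolated)
Conditions: dimethyl (1-diazo-2-oxopropyl)phosphonate, K2CO3, MeOH/THF, 0 °C to rt; then 40 °C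
Reagents that add atoms: dimethyl (1-diazo-2-oxopropyl)phosphonate (Ohira–Bestmann reagent), COP(=O)(OC)C(=[N+]=[N-])C(C)=O
Why: Seyferth–Gilbert homologation in its Ohira–Bestmann form: methanolysis of the reagent releases the diazomethylphosphonate anion, which adds to the aldehyde, and the derived alkylidene carbene gives the terminal alkyne by 1,2-hydride shift under conditions known to preserve α-stereocentres of β-silyloxy aldehydes; continued exposure to K2CO3/MeOH then methanolyses the two phenolic silyl ethers while the alkyl TIPS ether stays.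

Step 9
Reactants: 15 4,4'-{(2R)-2-[(TIPS-oxy)methyl]but-3-yne-1,1-diyl}bis(2,6-dimethoxyphenol)
Product: 17 (1S,2S)-1-(4-hydroxy-3,5-dimethoxyphenyl)-3-iodo-6,8-dimethoxy-2-[(TIPS-oxy)methyl]-1,2-dihydronaphthalen-7-ol, via iodo spirodienone 16 (not isolated)
Conditions: NIS (1.05 equiv), NaHCO3, CH2Cl2/(CF3)2CHOH, −20 to 0 °C; then CF3SO3H, −20 to 0 °C
Reagents that add atoms: N-iodosuccinimide, O=C1CCC(=O)N1I
Why: Proposed new method: NIS, made more electrophilic by hydrogen bonding to the fluorinated alcohol, forms an iodonium ion on the terminal alkyne, the para carbon of one phenol (the future C4a) opens it at the terminal carbon C4 to give the iodo spirodienone 16 with iodine on C3, and triflic acid then protonates the dienone so that C1 shifts from C4a to the neighbouring C8a with rearomatisation. The closest known reaction types are the electrophilic ipso-iodocyclisation of para-oxygenated 4-aryl-1-alkynes with internal alkynes to spiro[4.5]trienones and the acid-mediated dienone–phenol rearrangement; new here are the terminal alkyne, the free phenol as the ring that is dearomatised, and the telescoping of both events. The spirocycle closes 5-endo-dig, the only mode the two-atom tether C1–C2 allows, and ring B is closed by the ring-expanding 1,2-shift, which may be concerted or run through ionisation to the C1 cation (a protonated quinone methide of the second aryl group) and 6-endo Friedel–Crafts reclosure at C8a, made easy by the cis relation of ring A and C2 across C3=C4. C1 becomes stereogenic here and is controlled by C2: the diastereotopic aryl group that spirocyclises should be the one that leaves the spectator aryl anti to the silyloxymethyl group on the cyclopentene, a concerted shift retains this, and a stepwise shift recloses, reversibly under acid, to the same more stable trans isomer. Ipso rather than ortho attack is required, since ortho attack would give the 5,6,7-oxygenated isomer; the para carbon of a 4-alkylphenol held unprotonated by NaHCO3 is its most nucleophilic site, and 5-endo opening of the iodonium is less strained than the 6-endo alternative. Migration of C1 rather than vinylic C4 is required; C1 is secondary, benzylic and conjugated to a para-hydroxyaryl donor, whereas migration of C4 would build charge next to the iodine-bearing carbon. One equivalent of NIS at low temperature limits ring iodination, and the TIPS ether and the uninvolved C2 centre should survive the short cold acid treatment.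

Step 10
Reactants: 17 (1S,2S)-1-(4-hydroxy-3,5-dimethoxyphenyl)-3-iodo-6,8-dimethoxy-2-[(TIPS-oxy)methyl]-1,2-dihydronaphthalen-7-ol
Product: 18 (1S,2R)-7-hydroxy-1-(4-hydroxy-3,5-dimethoxyphenyl)-6,8-dimethoxy-2-[(TIPS-oxy)methyl]-1,2-dihydronaphthalene-3-carbaldehyde
Conditions: Pd(OAc)2 (cat.), dppp, CO (1 atm), Et3SiH (slow addition), Et3N, DMF, 70 °C
Reagents that add atoms: carbon monoxide, [C-]#[O+]
Why: Palladium-catalysed reductive carbonylation of an alkenyl iodide: oxidative addition to zerovalent palladium formed in situ, CO insertion and hydride transfer from the silane to the acyl–palladium give the enal; the TIPS ether keeps the C9 oxygen from trapping the acyl–palladium as a butenolide, the phenols flanked by two methoxy groups are poor nucleophiles toward it, and neither stereocentre is involved.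

Step 11
Reactants: 18 (1S,2R)-7-hydroxy-1-(4-hydroxy-3,5-dimethoxyphenyl)-6,8-dimethoxy-2-[(TIPS-oxy)methyl]-1,2-dihydronaphthalene-3-carbaldehyde
Product: 19 (1S,2R)-7-hydroxy-1-(4-hydroxy-3,5-dimethoxyphenyl)-2-(hydroxymethyl)-6,8-dimethoxy-1,2-dihydronaphthalene-3-carbaldehyde
Conditions: HF·pyridine, pyridine/THF, 0 °C to rt
Reagents that add atoms: none
Why: Fluoride cleavage of a primary silyl ether under buffered conditions that leave the enal, the phenols and the labile C1 centre alone; any phenolic triethylsilyl ether picked up in step 10 is removed at the same time.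

## Compound list

1 | sinapic acid, (E)-3-(4-hydroxy-3,5-dimethoxyphenyl)prop-2-enoic acid | COc1cc(/C=C/C(=O)O)cc(OC)c1O | starting material
2 | 2,6-dimethoxyphenol | COc1cccc(OC)c1O | starting material
3 | 3,3-bis(4-hydroxy-3,5-dimethoxyphenyl)propanoic acid | COc1cc(C(CC(=O)O)c2cc(OC)c(O)c(OC)c2)cc(OC)c1O | intermediate
4 | tert-butyldimethylsilyl 3,3-bis[4-(TBS-oxy)-3,5-dimethoxyphenyl]propanoate | COc1cc(C(CC(=O)O[Si](C)(C)C(C)(C)C)c2cc(OC)c(O[Si](C)(C)C(C)(C)C)c(OC)c2)cc(OC)c1O[Si](C)(C)C(C)(C)C | intermediate
5 | 3,3-bis[4-(TBS-oxy)-3,5-dimethoxyphenyl]propanoic acid | COc1cc(C(CC(=O)O)c2cc(OC)c(O[Si](C)(C)C(C)(C)C)c(OC)c2)cc(OC)c1O[Si](C)(C)C(C)(C)C | intermediate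
6 | (S)-4-benzyl-2-oxazolidinone | O=C1N[C@@H](Cc2ccccc2)CO1 | starting material
7 | mixed anhydride of 5 with pivalic acid | COc1cc(C(CC(=O)OC(=O)C(C)(C)C)c2cc(OC)c(O[Si](C)(C)C(C)(C)C)c(OC)c2)cc(OC)c1O[Si](C)(C)C(C)(C)C | intermediate
8 | (4S)-4-benzyl-3-{3,3-bis[4-(TBS-oxy)-3,5-dimethoxyphenyl]propanoyl}oxazolidin-2-one | COc1cc(C(CC(=O)N2C(=O)OC[C@@H]2Cc2ccccc2)c2cc(OC)c(O[Si](C)(C)C(C)(C)C)c(OC)c2)cc(OC)c1O[Si](C)(C)C(C)(C)C | intermediate
9 | trichlorotitanium (Z)-enolate of 8 | COc1cc(C(/C=C(\O[Ti](Cl)(Cl)Cl)N2C(=O)OC[C@@H]2Cc2ccccc2)c2cc(OC)c(O[Si](C)(C)C(C)(C)C)c(OC)c2)cc(OC)c1O[Si](C)(C)C(C)(C)C | intermediate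
10 | (4S)-4-benzyl-3-{(2R)-3,3-bis[4-(TBS-oxy)-3,5-dimethoxyphenyl]-2-(dimethoxymethyl)propanoyl}oxazolidin-2-one | COc1cc(C([C@H](C(OC)OC)C(=O)N2C(=O)OC[C@@H]2Cc2ccccc2)c2cc(OC)c(O[Si](C)(C)C(C)(C)C)c(OC)c2)cc(OC)c1O[Si](C)(C)C(C)(C)C | intermediate
11 | (2S)-3,3-bis[4-(TBS-oxy)-3,5-dimethoxyphenyl]-2-(dimethoxymethyl)propan-1-ol | COc1cc(C([C@H](C(OC)OC)CO)c2cc(OC)c(O[Si](C)(C)C(C)(C)C)c(OC)c2)cc(OC)c1O[Si](C)(C)C(C)(C)C | intermediate
12 | (2S)-3,3-bis[4-(TBS-oxy)-3,5-dimethoxyphenyl]-2-(dimethoxymethyl)propyl TIPS ether | COc1cc(C([C@H](C(OC)OC)CO[Si](C(C)C)(C(C)C)C(C)C)c2cc(OC)c(O[Si](C)(C)C(C)(C)C)c(OC)c2)cc(OC)c1O[Si](C)(C)C(C)(C)C | intermediate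
13 | (2S)-3,3-bis[4-(TBS-oxy)-3,5-dimethoxyphenyl]-2-[(TIPS-oxy)methyl]propanal | COc1cc(C([C@H](C=O)CO[Si](C(C)C)(C(C)C)C(C)C)c2cc(OC)c(O[Si](C)(C)C(C)(C)C)c(OC)c2)cc(OC)c1O[Si](C)(C)C(C)(C)C | intermediate
14 | (2R)-1,1-bis[4-(TBS-oxy)-3,5-dimethoxyphenyl]-2-[(TIPS-oxy)methyl]but-3-yne | COc1cc(C([C@@H](CO[Si](C(C)C)(C(C)C)C(C)C)C#C)c2cc(OC)c(O[Si](C)(C)C(C)(C)C)c(OC)c2)cc(OC)c1O[Si](C)(C)C(C)(C)C | intermediate
15 | 4,4'-{(2R)-2-[(TIPS-oxy)methyl]but-3-yne-1,1-diyl}bis(2,6-dimethoxyphenol) | COc1cc(C([C@@H](CO[Si](C(C)C)(C(C)C)C(C)C)C#C)c2cc(OC)c(O)c(OC)c2)cc(OC)c1O | intermediate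
16 | (3S,4S)-4-(4-hydroxy-3,5-dimethoxyphenyl)-2-iodo-7,9-dimethoxy-3-[(TIPS-oxy)methyl]spiro[4.5]deca-1,6,9-trien-8-one | O=C1C(OC)=CC2(C=C1OC)C=C(I)[C@H](CO[Si](C(C)C)(C(C)C)C(C)C)[C@H]2c1cc(OC)c(O)c(OC)c1 | intermediate
17 | (1S,2S)-1-(4-hydroxy-3,5-dimethoxyphenyl)-3-iodo-6,8-dimethoxy-2-[(TIPS-oxy)methyl]-1,2-dihydronaphthalen-7-ol (aryl and silyloxymethyl trans) | COc1cc([C@H]2c3c(cc(OC)c(O)c3OC)C=C(I)[C@@H]2CO[Si](C(C)C)(C(C)C)C(C)C)cc(OC)c1O | intermediate
18 | (1S,2R)-7-hydroxy-1-(4-hydroxy-3,5-dimethoxyphenyl)-6,8-dimethoxy-2-[(TIPS-oxy)methyl]-1,2-dihydronaphthalene-3-carbaldehyde | COc1cc([C@H]2c3c(cc(OC)c(O)c3OC)C=C(C=O)[C@@H]2CO[Si](C(C)C)(C(C)C)C(C)C)cc(OC)c1O | intermediate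
19 | (1S,2R)-7-hydroxy-1-(4-hydroxy-3,5-dimethoxyphenyl)-2-(hydroxymethyl)-6,8-dimethoxy-1,2-dihydronaphthalene-3-carbaldehyde | COc1cc([C@H]2c3c(cc(OC)c(O)c3OC)C=C(C=O)[C@@H]2CO)cc(OC)c1O | target

## Step count and least certain steps

Total step count: 11. Longest linear sequence: 11 steps, from sinapic acid 1.

**Step 9 (key step).** Several processes can divert it:
- Failure of the terminal alkyne to engage: ring iodination, oxidation of a phenol to a quinone methide, or iodination of the alkyne C–H takes over because the iodonium must be opened at its less substituted carbon.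
- Ortho instead of ipso closure, since the ortho carbons are activated by two methoxy groups.
- Migration of the vinylic carbon instead of C1.
- Erosion of C2 by proton loss from the C1 cation.
- Acid cleavage of the silyl ether.

The fallback forms the same two bonds by known reactions; it sets out from aldehyde 13 and comes back at enal 18. Pinnick oxidation of 13 (NaClO2, NaH2PO4, 2-methylbut-2-ene) would give the acid F1. Its acid chloride F2 ((COCl)2, cat. DMF) reacts with diazomethane to the diazoketone F3, and buffered fluoride (Bu4NF/AcOH, 0 °C) frees the phenols to give the bis-phenol diazoketone F4. In CF3CO2H at −20 °C the protonated diazoketone is attacked by the para carbon of one phenol with loss of N2, the classical acid-promoted Ar1-5 dearomatising alkylation of phenolic diazoketones; this gives the spirodienedione F5 with C4–C4a in place. Dienone–phenol rearrangement (CF3SO3H, CH2Cl2) then gives the trans 3-tetralone F6; here the only competitor of the para-hydroxybenzylic C1 is a methylene next to a ketone. The 2,4,6-triisopropylbenzenesulfonylhydrazone F7 undergoes a Shapiro reaction (excess n-BuLi, deprotonation at benzylic C4) to the vinyllithium F8, and DMF formylates it to 18.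

**Step 1.** Attack of the cation through the position meta to the hydroxyl of 2 (activated by two methoxy groups) and self-condensation of 1 could lower regiochemical purity and conversion. The fallback fixes the C–aryl bond with a carbon–bromine bond; it sets out from 1, 2 and 6 and comes back at imide 8.
- Silylation of 1 gives the silyl ester F9, hydrolysed with aqueous acetic acid to O-TBS-sinapic acid F10.
- Its mixed pivalic anhydride F11 acylates 6 (LiCl, Et3N) to the N-enoyl imide F12.
- Bromination of 2 para to the hydroxyl gives 4-bromo-2,6-dimethoxyphenol F13 (also commercial), silylated to the aryl bromide F14 and converted with magnesium into the Grignard reagent F15.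
- CuBr·SMe2-mediated conjugate addition of F15 to F12 gives 8.

**Step 4.** The hindered β,β-diaryl enolate may react sluggishly with the bulky, weakly electrophilic dimethoxycarbenium ion. That gives time for TiCl4 to be sequestered by the aryl ether oxygens, for ring formylation, or for silyl ether loss. The fallback uses a small, reactive electrophile and avoids the later acetal hydrolysis; it sets out from imide 8 through the same enolate 9 and comes back at aldehyde 13.
- Alkylation of 9 with benzyl chloromethyl ether gives the benzyloxymethyl imide F16.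
- LiBH4 gives the alcohol F17, and TIPSCl/imidazole the silyl ether F18.
- Hydrogenolysis (H2, Pd/C; no alkyne is present yet) gives the alcohol F19.
- Dess–Martin periodinane oxidises F19 to 13.

**Step 8.** Epimerisation at C2 or β-elimination of the silyloxy group can occur while the aldehyde sits in basic methanol, and methanolysis of the hindered aryl silyl ethers may be slow. The fallback avoids base at the aldehyde stage; it sets out from 13 and comes back at 14 and then 15. Dibromoolefination (CBr4, PPh3, Et3N) gives the dibromoalkene F20. n-BuLi at −78 °C followed by aqueous NH4Cl (Corey–Fuchs sequence) gives 14. Bu4NF/AcOH at 0 °C removes only the aryl silyl groups to give 15.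

**Step 10.** Possible failures are hydrodeiodination before CO insertion, conjugate reduction of the product enal by the silane, and capture of the acyl–palladium by a phenol. The fallback drops the hydride source; it sets out from 17 and comes back at 18. Methoxycarbonylation (Pd(OAc)2, dppp, CO, MeOH, Et3N) gives the methyl ester F21. i-Bu2AlH in excess reduces it to the allylic alcohol F22. MnO2 oxidises F22 to 18.

## Further compounds

F1 | step 9 | (2S)-3,3-bis[4-(TBS-oxy)-3,5-dimethoxyphenyl]-2-[(TIPS-oxy)methyl]propanoic acid | COc1cc(C([C@H](C(=O)O)CO[Si](C(C)C)(C(C)C)C(C)C)c2cc(OC)c(O[Si](C)(C)C(C)(C)C)c(OC)c2)cc(OC)c1O[Si](C)(C)C(C)(C)C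
F2 | step 9 | (2S)-3,3-bis[4-(TBS-oxy)-3,5-dimethoxyphenyl]-2-[(TIPS-oxy)methyl]propanoyl chloride | COc1cc(C([C@H](C(=O)Cl)CO[Si](C(C)C)(C(C)C)C(C)C)c2cc(OC)c(O[Si](C)(C)C(C)(C)C)c(OC)c2)cc(OC)c1O[Si](C)(C)C(C)(C)C
F3 | step 9 | (3S)-1-diazo-4,4-bis[4-(TBS-oxy)-3,5-dimethoxyphenyl]-3-[(TIPS-oxy)methyl]butan-2-one | COc1cc(C([C@H](C(=O)C=[N+]=[N-])CO[Si](C(C)C)(C(C)C)C(C)C)c2cc(OC)c(O[Si](C)(C)C(C)(C)C)c(OC)c2)cc(OC)c1O[Si](C)(C)C(C)(C)C
F4 | step 9 | (3S)-1-diazo-4,4-bis(4-hydroxy-3,5-dimethoxyphenyl)-3-[(TIPS-oxy)methyl]butan-2-one | COc1cc(C([C@H](C(=O)C=[N+]=[N-])CO[Si](C(C)C)(C(C)C)C(C)C)c2cc(OC)c(O)c(OC)c2)cc(OC)c1O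
F5 | step 9 | (3S,4S)-4-(4-hydroxy-3,5-dimethoxyphenyl)-7,9-dimethoxy-3-[(TIPS-oxy)methyl]spiro[4.5]deca-6,9-diene-2,8-dione | O=C1C(OC)=CC2(C=C1OC)CC(=O)[C@H](CO[Si](C(C)C)(C(C)C)C(C)C)[C@H]2c1cc(OC)c(O)c(OC)c1
F6 | step 9 | (1S,2S)-7-hydroxy-1-(4-hydroxy-3,5-dimethoxyphenyl)-6,8-dimethoxy-2-[(TIPS-oxy)methyl]-1,4-dihydronaphthalen-3(2H)-one | COc1cc([C@H]2c3c(cc(OC)c(O)c3OC)CC(=O)[C@@H]2CO[Si](C(C)C)(C(C)C)C(C)C)cc(OC)c1O
F7 | step 9 | 2,4,6-triisopropylbenzenesulfonylhydrazone of F6 | COc1cc([C@H]2c3c(cc(OC)c(O)c3OC)CC(=NNS(=O)(=O)c3c(C(C)C)cc(C(C)C)cc3C(C)C)[C@@H]2CO[Si](C(C)C)(C(C)C)C(C)C)cc(OC)c1O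
F8 | step 9 | C3-lithio-1,2-dihydronaphthalene derived from F7, both phenols as lithium phenoxides | COc1cc([C@H]2c3c(cc(OC)c(O[Li])c3OC)C=C([Li])[C@@H]2CO[Si](C(C)C)(C(C)C)C(C)C)cc(OC)c1O[Li]
F9 | step 1 | tert-butyldimethylsilyl (E)-3-[4-(TBS-oxy)-3,5-dimethoxyphenyl]prop-2-enoate | COc1cc(/C=C/C(=O)O[Si](C)(C)C(C)(C)C)cc(OC)c1O[Si](C)(C)C(C)(C)C
F10 | step 1 | (E)-3-[4-(TBS-oxy)-3,5-dimethoxyphenyl]prop-2-enoic acid | COc1cc(/C=C/C(=O)O)cc(OC)c1O[Si](C)(C)C(C)(C)C
F11 | step 1 | mixed anhydride of F10 with pivalic acid | COc1cc(/C=C/C(=O)OC(=O)C(C)(C)C)cc(OC)c1O[Si](C)(C)C(C)(C)C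
F12 | step 1 | (4S)-4-benzyl-3-{(E)-3-[4-(TBS-oxy)-3,5-dimethoxyphenyl]prop-2-enoyl}oxazolidin-2-one | COc1cc(/C=C/C(=O)N2C(=O)OC[C@@H]2Cc2ccccc2)cc(OC)c1O[Si](C)(C)C(C)(C)C
F13 | step 1 | 4-bromo-2,6-dimethoxyphenol | COc1cc(Br)cc(OC)c1O
F14 | step 1 | (4-bromo-2,6-dimethoxyphenoxy)(tert-butyl)dimethylsilane | COc1cc(Br)cc(OC)c1O[Si](C)(C)C(C)(C)C
F15 | step 1 | [4-(TBS-oxy)-3,5-dimethoxyphenyl]magnesium bromide | COc1cc([Mg]Br)cc(OC)c1O[Si](C)(C)C(C)(C)C
F16 | step 4 | (4S)-4-benzyl-3-{(2R)-2-[(benzyloxy)methyl]-3,3-bis[4-(TBS-oxy)-3,5-dimethoxyphenyl]propanoyl}oxazolidin-2-one | COc1cc(C([C@H](COCc2ccccc2)C(=O)N2C(=O)OC[C@@H]2Cc2ccccc2)c2cc(OC)c(O[Si](C)(C)C(C)(C)C)c(OC)c2)cc(OC)c1O[Si](C)(C)C(C)(C)C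
F17 | step 4 | (2S)-2-[(benzyloxy)methyl]-3,3-bis[4-(TBS-oxy)-3,5-dimethoxyphenyl]propan-1-ol | COc1cc(C([C@H](COCc2ccccc2)CO)c2cc(OC)c(O[Si](C)(C)C(C)(C)C)c(OC)c2)cc(OC)c1O[Si](C)(C)C(C)(C)C
F18 | step 4 | (2R)-2-[(benzyloxy)methyl]-3,3-bis[4-(TBS-oxy)-3,5-dimethoxyphenyl]propyl TIPS ether | COc1cc(C([C@H](COCc2ccccc2)CO[Si](C(C)C)(C(C)C)C(C)C)c2cc(OC)c(O[Si](C)(C)C(C)(C)C)c(OC)c2)cc(OC)c1O[Si](C)(C)C(C)(C)C
F19 | step 4 | (2R)-3,3-bis[4-(TBS-oxy)-3,5-dimethoxyphenyl]-2-[(TIPS-oxy)methyl]propan-1-ol | COc1cc(C([C@H](CO)CO[Si](C(C)C)(C(C)C)C(C)C)c2cc(OC)c(O[Si](C)(C)C(C)(C)C)c(OC)c2)cc(OC)c1O[Si](C)(C)C(C)(C)C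
F20 | step 8 | (3R)-1,1-dibromo-4,4-bis[4-(TBS-oxy)-3,5-dimethoxyphenyl]-3-[(TIPS-oxy)methyl]but-1-ene | COc1cc(C([C@@H](CO[Si](C(C)C)(C(C)C)C(C)C)C=C(Br)Br)c2cc(OC)c(O[Si](C)(C)C(C)(C)C)c(OC)c2)cc(OC)c1O[Si](C)(C)C(C)(C)C
F21 | step 10 | methyl (1S,2R)-7-hydroxy-1-(4-hydroxy-3,5-dimethoxyphenyl)-6,8-dimethoxy-2-[(TIPS-oxy)methyl]-1,2-dihydronaphthalene-3-carboxylate | COc1cc([C@H]2c3c(cc(OC)c(O)c3OC)C=C(C(=O)OC)[C@@H]2CO[Si](C(C)C)(C(C)C)C(C)C)cc(OC)c1O
F22 | step 10 | (1S,2R)-1-(4-hydroxy-3,5-dimethoxyphenyl)-3-(hydroxymethyl)-6,8-dimethoxy-2-[(TIPS-oxy)methyl]-1,2-dihydronaphthalen-7-ol | COc1cc([C@H]2c3c(cc(OC)c(O)c3OC)C=C(CO)[C@@H]2CO[Si](C(C)C)(C(C)C)C(C)C)cc(OC)c1O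
A1 | alternative 1 | dimethyl (E)-2-{[4-(benzyloxy)-2-bromo-3,5-dimethoxyphenyl]methylidene}butanedioate | COC(=O)C/C(=C\c1cc(OC)c(OCc2ccccc2)c(OC)c1Br)C(=O)OC
A2 | alternative 1 | N'-{(E)-[4-(benzyloxy)-3,5-dimethoxyphenyl]methylidene}-4-methylbenzenesulfonohydrazide | COc1cc(/C=N/NS(=O)(=O)c2ccc(C)cc2)cc(OC)c1OCc1ccccc1
A3 | alternative 1 | dimethyl trans-7-(benzyloxy)-1-[4-(benzyloxy)-3,5-dimethoxyphenyl]-6,8-dimethoxy-1,2-dihydronaphthalene-2,3-dicarboxylate | COc1cc([C@H]2c3c(cc(OC)c(OCc4ccccc4)c3OC)C=C(C(=O)OC)[C@@H]2C(=O)OC)cc(OC)c1OCc1ccccc1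
A4 | alternative 2 | methyl (E)-4-[4-(benzyloxy)-3,5-dimethoxyphenyl]-3-[(TBS-oxy)methyl]-2-[(4-methoxyfuran-2-yl)methylidene]-7-oxohept-5-ynoate | COc1cc([C@H]([C@@H](CO[Si](C)(C)C(C)(C)C)/C(C(=O)OC)=C\c2cc(OC)co2)C#CC=O)cc(OC)c1OCc1ccccc1
A5 | alternative 2 | methyl trans-1-[4-(benzyloxy)-3,5-dimethoxyphenyl]-8-formyl-7-hydroxy-6-methoxy-2-[(TBS-oxy)methyl]-1,2-dihydronaphthalene-3-carboxylate | COc1cc([C@H]2c3c(cc(OC)c(O)c3C=O)C=C(C(=O)OC)[C@@H]2CO[Si](C)(C)C(C)(C)C)cc(OC)c1OCc1ccccc1
A6 | alternative 3 | trans-5-(benzyloxy)-3-[4-(benzyloxy)-3,5-dimethoxyphenyl]-4,6-dimethoxy-2-[(TBS-oxy)methyl]indan-1-one | COc1cc([C@H]2c3c(cc(OC)c(OCc4ccccc4)c3OC)C(=O)[C@@H]2CO[Si](C)(C)C(C)(C)C)cc(OC)c1OCc1ccccc1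
A7 | alternative 3 | trans-7-(benzyloxy)-1-[4-(benzyloxy)-3,5-dimethoxyphenyl]-6,8-dimethoxy-2-[(TBS-oxy)methyl]-1,4-dihydronaphthalen-3(2H)-one | COc1cc([C@H]2c3c(cc(OC)c(OCc4ccccc4)c3OC)CC(=O)[C@@H]2CO[Si](C)(C)C(C)(C)C)cc(OC)c1OCc1ccccc1
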